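The readings are calculated on assumed constants; noise was put on by code.

In a one-step world the target would climb at one steady rate from the first instant. The two earlier runs did not look like that, and the flask differs from them in its precatalyst, so I asked what those runs say about the precatalyst.

| flask | starting material | second substrate | reagent | precatalyst | added ligand | remark |
|---|---|---|---|---|---|---|
| south-east | 0.80 M | 0.40 M | 0.88 M | 5 mM | 25 mM | run made earlier |
| east | 0.80 M | 0.40 M | 0.88 M | 7.5 mM | 25 mM | run made earlier |
| flask | 0.80 M | 0.400 M | 0.880 M | 10 mM | 25 mM |  |

| south-east: time / min | south-east: target / % | east: time / min | east: target / % |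
|---|---|---|---|
| 4.00 | 0 | 4.00 | 0.5 |
| 12.0 | 2.3 | 8.00 | 0.5 |
| 20.0 | 0.9 | 15.0 | 1.0 |
| 30.0 | 6.8 | 25.0 | 5.1 |
| 50.0 | 11.4 | 50.0 | 13.8 |

(scatter of a reading: 1 percentage point)

1. factor on the rate of making target when 30% of the starting material are converted if reagent is charged twice over
2. factor on the rate when 30% of the starting material are converted if precatalyst is charged at 1.0 mM instead

- no earlier run changes the charge of reagent; that part of a forecast is a guess

I took the runs in slow motion. In the first instants, at 4.00 min and 4.00 min, the readings of 0% and 0.5% could not be told from zero, given a scatter of 1 percentage point. In the middle the target rose along a line. I turned its late slope into molar terms and divided by the precatalyst charged, which gave the turnover rate per catalyst charged. It read 0.368 min⁻¹ in the south-east run and 0.371 min⁻¹ in the east run, so I carried their mean, 0.370 min⁻¹, trusting the match no closer than that scatter allows. Equal values at different charges mean first order in catalyst, so I reckoned a factor of 0.100 for 1.0 mM.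

Integrating that steady rate gives target = rate × (time − lag). The lines met zero at 0.435 min and 10.3 min, which are poor readings of the lag. In the flask I expected 0.00370 M min⁻¹, so 30% conversion needed 64.9 min of running, plus the lag.

Toward that point, with reagent going one for one with the target, 0.640 M of reagent would stand beside 0.560 M of starting material. No run varied reagent, and a doubled charge would by the same count leave 1.52 M of reagent at that point, a factor of 2.38 on what stood there, so an order between zero and one allowed a factor from 1 to 2.38, and I guessed order one half, which gives 1.54.

The forecast, of the order in precatalyst saying “and I take about 0.8”, gave 1.3 and 0.15, which differ from my two factors.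

The flask gave 1.60 and 0.0985.

    starting material + free catalyst ⇌ catalyst intermediate A (K = 20.0 L mol⁻¹, k = 5.80 L mol⁻¹ min⁻¹)
    reagent + catalyst intermediate A → free catalyst + target (k = 1.30 L mol⁻¹ min⁻¹)
    second substrate + free catalyst ⇌ catalyst intermediate B (K = 3.30 L mol⁻¹, k = 2.70 L mol⁻¹ min⁻¹)
    reagent + catalyst intermediate B → free catalyst + second product (k = 0.940 L mol⁻¹ min⁻¹)
    free catalyst + added ligand ⇌ idle complex, settled at all times (K = 83.0 L mol⁻¹)
    precatalyst → free catalyst (k = 0.0550 min⁻¹)

When 30% of the starting material was converted, after 70.9 min, catalyst intermediate A, the resting state of the round, held 44.9% of the catalyst. The flask then made target at 0.00355 M min⁻¹, against the 0.00370 M min⁻¹ from the carried turnover rate. At 1.0 mM of precatalyst, that turnover rate gives 3.70 × 10⁻⁴ M min⁻¹, and the simulation gives 3.50 × 10⁻⁴ M min⁻¹.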